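**Strategy.** Ring B is cut from ring A across C9–C10 and C5–C6. The shared bond C5–C10 joins the methyl-bearing quaternary C10 to C5, the α-carbon of the C4 ketone, so it is the alkene of a 2-methyl-2-ene-1,4-dione, while C6–C9 with O8 is a 2-silyloxybutadiene. One catalytic enantioselective Diels–Alder reaction of these two achiral partners, 2-methylcyclohex-2-ene-1,4-dione (4) and 2-(triisopropylsilyloxy)buta-1,3-diene (2), closes ring B, fixes C10 in absolute sense and places O8 in a regiodefined C7=C8 enol silane. Afterwards C5 is made trigonal and kept so until C1, C7, C8 and C6 are set; the trans fusion is created last.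

Key step: step 4

Remark: positions are numbered as in eudesmanes (ring A: C1–C5 and C10; ring B: C5–C10; side chain C11–C13 on C7; "decalin" names use this numbering); β is the face of the C10 methyl group.
Remark: the sense of induction in step 4 is assigned from the accepted pre-transition-state model of protonated oxazaborolidines, which calls for the (S)-prolinol-derived catalyst; should the adduct prove antipodal, the (R)-prolinol is used with no other change.

Step 1
Reactants: 1 but-3-en-2-one (methyl vinyl ketone)
Product: 2 2-(triisopropylsilyloxy)buta-1,3-diene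
Conditions: TIPSOTf, Et3N, Et2O, 0 → 23 °C
Reagents that add atoms: triisopropylsilyl triflate, CC(C)[Si](C(C)C)(C(C)C)OS(=O)(=O)C(F)(F)F
Why: Soft enolisation (O-silylation of the enone by the silyl triflate, then deprotonation of the methyl group by the amine) gives the 2-silyloxydiene (silyl enol ether formation).

Step 2
Reactants: 3 3-methylcyclohex-2-en-1-one
Product: 4 2-methylcyclohex-2-ene-1,4-dione
Conditions: Pd(OH)2 on carbon (5 mol %), t-BuOOH, K2CO3 (0.25 equiv), CH2Cl2, 4 → 23 °C
Reagents that add atoms: tert-butyl hydroperoxide, CC(C)(C)OO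
Why: Palladium-catalysed γ-oxidation of an α,β-enone to the 1,4-enedione: hydrogen abstraction at the ring CH2 allylic to the enone alkene and trapping by tert-butylperoxyl give a peroxide that collapses to the second ketone.

Step 3
Reactants: 5 (S)-diphenyl(pyrrolidin-2-yl)methanol; 6 2-methylphenylboronic acid
Product: 7 (S)-3,3-diphenyl-1-(2-methylphenyl)tetrahydro-1H,3H-pyrrolo[1,2-c][1,3,2]oxazaborole
Conditions: toluene, reflux, Dean–Stark trap (−H2O)
Reagents that add atoms: none
Why: Condensation of the amino alcohol with the boronic acid under azeotropic removal of water gives the B-aryl oxazaborolidine (cyclic aminoboronate formation); the stereocentre comes unchanged from the prolinol.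

Step 4
Reactants: 4 2-methylcyclohex-2-ene-1,4-dione; 2 2-(triisopropylsilyloxy)buta-1,3-diene
Product: 8 (4aR,8aS)-4a-methyl-6-(triisopropylsilyloxy)-2,3,4a,5,8,8a-hexahydronaphthalene-1,4-dione (cis-fused adduct: 10β-methyl and 5β-H; C1 and C4 ketones; C7=C8 enol silane)
Conditions: 7 (20 mol %), Tf2NH (17 mol %), CH2Cl2, −78 → −40 °C
Reagents that add atoms: none
Why: Protonation of 7 by Tf2NH gives a cationic boron Lewis acid that binds the C4 carbonyl of 4 at the lone pair next to the vinylic C5–H, so that C10 becomes the electrophilic β-carbon and the CH2 terminus adjacent to the silyloxy carbon of 2 bonds to it in a concerted, asynchronous [4+2] cycloaddition. The closest known reaction type is the oxazaborolidinium-catalysed enantioselective Diels–Alder reaction of quinones and enediones with 2-silyloxybutadienes. Ring B, the only ring closed, is formed in intermolecular [4+2] mode, the bonds C9–C10 and C5–C6 arising in the same cycloaddition. The configuration of the quaternary C10 is controlled by the catalyst, which shields one face of the bound dienophile, and that of C5 by the suprafacial addition, which makes the fusion cis. The step needs regioselectivity (O8 on C8 and not on C7), secured by activation through the C4 carbonyl and the polarisation of the diene, and chemoselectivity, secured by the single doubly activated alkene of 4 and the acid-tolerant triisopropylsilyl enol ether.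

Step 5
Reactants: 8 cis-fused adduct
Product: 9 (4aR,8aS)-4a-methyl-2,3,4a,8a-tetrahydronaphthalene-1,4,6(5H)-trione (cis-fused enetrione: C1, C4 and C8 ketones; C6=C7)
Conditions: Pd(OAc)2 (1.1 equiv), MeCN, 23 °C
Reagents that add atoms: none
Why: Saegusa–Ito oxidation: the enol silane is converted into a palladium enolate at C7, and β-hydride elimination, possible only towards C6, gives the 6-en-8-one without touching the ring A ketones.

Step 6
Reactants: 9 cis-fused enetrione
Product: 10 (4aR)-4a-methyl-6-(triisopropylsilyloxy)-2,3,4a,5-tetrahydronaphthalene-1,4-dione (silyloxy dienone: C5=C6 and C7=C8; O8 silylated; C1 and C4 ketones)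
Conditions: TIPSOTf (1.1 equiv), Et3N, CH2Cl2, −78 °C (9 used without purification)
Reagents that add atoms: triisopropylsilyl triflate, CC(C)[Si](C(C)C)(C(C)C)OS(=O)(=O)C(F)(F)F
Why: Soft enolisation: the silyl triflate activates the enone oxygen O8 (the most Lewis basic and least hindered carbonyl oxygen) and the amine removes the doubly activated C5–H (α to C4=O, γ to the enone), giving the linear silyl dienol ether; C5 is now trigonal, so its configuration no longer matters.

Step 7
Reactants: 10 silyloxy dienone
Product: 11 10β-methyl-8-(triisopropylsilyloxy)decala-5,7-diene-1β,4β-diol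
Conditions: LiAlH4, THF, −78 → −20 °C; aq. KNaC4H4O6 (potassium sodium tartrate) work-up
Reagents that add atoms: none
Why: Hydride reduction: the C1 ketone is attacked from the α face, anti to the methyl group on the adjacent quaternary C10 (general for ketones next to a methyl-bearing ring-fusion carbon), which sets the 1β-alcohol; the vinylogous C4 carbonyl undergoes 1,2-reduction to an allylic alcohol whose configuration (4β expected) is of no consequence, and the silyl dienol ether is inert to hydride.

Step 8
Reactants: 11 dienol silane diol; 12 allyl bromide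
Product: 13 7β-allyl-1β,4β-dihydroxy-10β-methyldecal-5-en-8-one (formed together with its C7 epimer; both enter step 9)
Conditions: Bu4N+ Ph3SiF2− (TBAT), THF, −78 → 0 °C
Reagents that add atoms: none
Why: Fluoride cleaves the silyl dienol ether to the ammonium dienolate regiospecifically, and this is alkylated by allyl bromide at its α-carbon C7 (enolate alkylation), leaving C5=C6 out of conjugation; the alcohols are much weaker acids than the conjugate acid of the stabilised dienolate and do not quench it, and the C7 configuration formed here is reset in step 9.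

Step 9
Reactants: 13 7β-allyl-1β,4β-dihydroxy-10β-methyldecal-5-en-8-one
Product: 15 7β-allyl-10β-methyldecal-5-ene-1β,4β,8α-triol, via trilithium dienolate 14 (not isolated)
Conditions: LiN(SiMe3)2 (3.3 equiv), THF, −78 °C; then Li (excess), NH3(l), −78 °C, slow addition of EtOH; NH4Cl
Reagents that add atoms: none
Why: Re-enolisation erases C7; ethanol then protonates the dienolate kinetically at the α-carbon C7 from the α face, anti to the C10 methyl, which makes the allyl group equatorial (7β), and the ketone so released is reduced at once by the dissolved lithium (dissolving-metal reduction) to the thermodynamically preferred equatorial 8α-alcohol, which hydride reagents would not give because axial attack at C8 is blocked by the syn-axial C10 methyl.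

Step 10
Reactants: 15 7β-allyl-10β-methyldecal-5-ene-1β,4β,8α-triol
Product: 16 7β-allyl-1β,8α-dihydroxy-10β-methyldecal-5-en-4-one
Conditions: MnO2 (activated, excess), CH2Cl2, 23 °C
Reagents that add atoms: none
Why: Manganese dioxide oxidises only the allylic C4 alcohol (chemoselective allylic oxidation) and so returns the C4 ketone, now conjugated with C5=C6.

Step 11
Reactants: 16 7β-allyl-1β,8α-dihydroxy-10β-methyldecal-5-en-4-one
Product: 17 7β-allyl-5α,6α-epoxy-1β,8α-dihydroxy-10β-methyldecalin-4-one
Conditions: 30% H2O2, NaOH (aq., 0.3 equiv), MeOH, 0 °C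
Reagents that add atoms: hydrogen peroxide, OO
Why: Weitz–Scheffer nucleophilic epoxidation: hydroperoxide adds to C6 of the enone from the α face, the β face being shielded by the C10 methyl that is 1,3 to C6, and closure of the enolate onto oxygen gives the 5α,6α-epoxide, which places the C6–O bond on the α face.

Step 12
Reactants: 17 7β-allyl-5α,6α-epoxy-1β,8α-dihydroxy-10β-methyldecalin-4-one
Product: 18 7β-allyl-1β,6α,8α-trihydroxy-10β-methyl-5α-H-decalin-4-one (trans-fused)
Conditions: SmI2 (2.5 equiv), THF/MeOH, −78 °C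
Reagents that add atoms: none
Why: Samarium diiodide cleaves the C5–O bond of the α,β-epoxy ketone by two single-electron transfers (reductive epoxide opening) and leaves C6–O untouched; protonation of the samarium enolate at C5 from the face anti to the C10 methyl gives the trans fusion, which is also the more stable one because all four ring substituents are then equatorial, so any 5β-H material converges on mild base contact.

Step 13
Reactants: 18 trans-fused triol ketone
Product: 19 7β-allyl-1β,6α-dihydroxy-10β-methyl-8α-(triethylsilyloxy)-5α-H-decalin-4-one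
Conditions: TESCl (1.05 equiv), imidazole, CH2Cl2, −20 °C
Reagents that add atoms: chlorotriethylsilane, CC[Si](CC)(CC)Cl
Why: Selective silylation: the C8 hydroxyl, flanked by a CH2 group, is the least hindered of the three (C1–OH is neopentyl; C6–OH lies between two methine carbons and is hydrogen-bonded to the C4 ketone), so one equivalent of chlorosilane at low temperature should react at O8 only.

Step 14
Reactants: 19 8α-triethylsilyl ether
Product: 20 7β-allyl-1β,6α-bis(tert-butyldimethylsilyloxy)-10β-methyl-8α-(triethylsilyloxy)-5α-H-decalin-4-one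
Conditions: TBSOTf (2.5 equiv), 2,6-lutidine, CH2Cl2, −78 → 0 °C
Reagents that add atoms: tert-butyldimethylsilyl triflate, CC(C)(C)[Si](C)(C)OS(=O)(=O)C(F)(F)F
Why: A silyl triflate with a hindered pyridine base silylates the two remaining hindered secondary alcohols (silyl ether formation) without enolising the ketone.

Step 15
Reactants: 20 fully silylated allyl ketone
Product: 22 2-[1β,6α-bis(tert-butyldimethylsilyloxy)-10β-methyl-4-oxo-8α-(triethylsilyloxy)-5α-H-decalin-7β-yl]acetaldehyde, via ozonide 21 (not isolated)
Conditions: O3, CH2Cl2, −78 °C; then PPh3, −78 → 23 °C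
Reagents that add atoms: ozone, [O-][O+]=O
Why: Ozonolysis with reductive work-up cleaves the only alkene to the C12 aldehyde and formaldehyde.

Step 16
Reactants: 22 C12 aldehyde
Product: 23 2-[1β,6α-bis(tert-butyldimethylsilyloxy)-10β-methyl-4-oxo-8α-(triethylsilyloxy)-5α-H-decalin-7β-yl]prop-2-enal
Conditions: 37% aq. CH2O, pyrrolidine (10 mol %), propionic acid (10 mol %), i-PrOH, 45 °C
Reagents that add atoms: formaldehyde, C=O
Why: Amine-catalysed α-methylenation of an aldehyde (Mannich condensation with formaldehyde, then elimination of the amine) is selective for the aldehyde over the hindered C4 ketone and installs C13.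

Step 17
Reactants: 23 2-substituted acrolein
Product: 24 2-[1β,6α-bis(tert-butyldimethylsilyloxy)-10β-methyl-4-oxo-8α-(triethylsilyloxy)-5α-H-decalin-7β-yl]prop-2-enoic acid
Conditions: NaClO2, NaH2PO4, 2-methyl-2-butene, t-BuOH/H2O, 0 → 23 °C
Reagents that add atoms: sodium chlorite, [Na+].[O-]Cl=O
Why: Pinnick oxidation converts the enal into the acrylic acid without touching the alkene, the ketone or the silyl ethers.

Step 18
Reactants: 24 acrylic acid
Product: 25 methyl 2-[1β,6α-bis(tert-butyldimethylsilyloxy)-10β-methyl-4-oxo-8α-(triethylsilyloxy)-5α-H-decalin-7β-yl]prop-2-enoate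
Conditions: TMSCHN2, PhMe/MeOH, 0 °C
Reagents that add atoms: trimethylsilyldiazomethane, C[Si](C)(C)C=[N+]=[N-]
Why: Esterification with trimethylsilyldiazomethane in methanol is fast and neutral and leaves the Michael acceptor alone.

Step 19
Reactants: 25 methyl acrylate with O8 triethylsilyl ether
Product: 26 methyl 2-[1β,6α-bis(tert-butyldimethylsilyloxy)-8α-hydroxy-10β-methyl-4-oxo-5α-H-decalin-7β-yl]prop-2-enoate
Conditions: PPTS (cat.), MeOH/CH2Cl2, 0 °C
Reagents that add atoms: none
Why: Mild acid-catalysed methanolysis removes the triethylsilyl ether much faster than the two hindered tert-butyldimethylsilyl ethers (selective desilylation).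

Step 20
Reactants: 27 ethyl 2-(hydroxymethyl)prop-2-enoate
Product: 28 ethyl 2-[(tert-butyldimethylsilyloxy)methyl]prop-2-enoate
Conditions: TBSCl, imidazole, DMF, 0 → 23 °C
Reagents that add atoms: tert-butyldimethylsilyl chloride, CC(C)(C)[Si](C)(C)Cl
Why: Silyl ether formation masks the primary hydroxyl of the acyl fragment.

Step 21
Reactants: 28 silylated ethyl ester
Product: 29 2-[(tert-butyldimethylsilyloxy)methyl]prop-2-enoic acid
Conditions: LiOH, THF/H2O, 0 °C; 1 M HCl to pH 4
Reagents that add atoms: lithium hydroxide, [Li+].[OH-]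
Why: Saponification of the ethyl ester in the cold followed by careful acidification gives the acid; the silyl ether survives both.

Step 22
Reactants: 26 8α-alcohol; 29 2-[(tert-butyldimethylsilyloxy)methyl]prop-2-enoic acid
Product: 31 tris(tert-butyldimethylsilyl) ether of the target (O1 O6 and the hydroxymethyl oxygen silylated), via mixed anhydride 30 (not isolated)
Conditions: 2,4,6-Cl3C6H2COCl, Et3N, THF, 0 °C; then 26, DMAP, toluene, 23 °C
Reagents that add atoms: none
Why: Yamaguchi esterification: DMAP attacks the mixed anhydride at the less hindered acrylic carbonyl and the acylpyridinium ion acylates the equatorial C8 hydroxyl, the only free one, with retention at C8.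

Step 23
Reactants: 31 tris(tert-butyldimethylsilyl) ether of the target
Product: 32 CNP0144895.1, methyl 2-[(1R,5S,6S,7S,8S,10R)-1,6-dihydroxy-8-{[2-(hydroxymethyl)prop-2-enoyl]oxy}-10-methyl-4-oxodecalin-7-yl]prop-2-enoate
Conditions: HF·pyridine, pyridine, THF, 0 → 23 °C
Reagents that add atoms: none
Why: Buffered hydrogen fluoride–pyridine cleaves the three silyl ethers (fluoride-driven desilylation) without the basic or strongly acidic conditions that would cause acyl migration, lactonisation onto C12 or β-elimination of the C6 hydroxyl.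

**Compound list**

1 | but-3-en-2-one (methyl vinyl ketone) | CC(=O)C=C | starting material
2 | 2-(triisopropylsilyloxy)buta-1,3-diene | C=CC(=C)O[Si](C(C)C)(C(C)C)C(C)C | intermediate
3 | 3-methylcyclohex-2-en-1-one | CC1=CC(=O)CCC1 | starting material
4 | 2-methylcyclohex-2-ene-1,4-dione | CC1=CC(=O)CCC1=O | intermediate
5 | (S)-diphenyl(pyrrolidin-2-yl)methanol | OC(c1ccccc1)(c1ccccc1)[C@@H]1CCCN1 | starting material
6 | 2-methylphenylboronic acid | Cc1ccccc1B(O)O | starting material
7 | (S)-3,3-diphenyl-1-(2-methylphenyl)tetrahydro-1H,3H-pyrrolo[1,2-c][1,3,2]oxazaborole | Cc1ccccc1B1OC(c2ccccc2)(c2ccccc2)[C@@H]2CCCN12 | intermediate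
8 | (4aR,8aS)-4a-methyl-6-(triisopropylsilyloxy)-2,3,4a,5,8,8a-hexahydronaphthalene-1,4-dione (cis-fused adduct) | CC(C)[Si](C(C)C)(C(C)C)OC=1C[C@@]2(C)C(=O)CCC(=O)[C@H]2CC=1 | intermediate
9 | (4aR,8aS)-4a-methyl-2,3,4a,8a-tetrahydronaphthalene-1,4,6(5H)-trione (cis-fused 6-ene-1,4,8-trione) | O=C1C[C@@]2(C)C(=O)CCC(=O)[C@H]2C=C1 | intermediate
10 | (4aR)-4a-methyl-6-(triisopropylsilyloxy)-2,3,4a,5-tetrahydronaphthalene-1,4-dione (5,7-diene, O8 silylated) | CC(C)[Si](C(C)C)(C(C)C)OC=1C[C@@]2(C)C(=O)CCC(=O)C2=CC=1 | intermediate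
11 | 10β-methyl-8-(triisopropylsilyloxy)decala-5,7-diene-1β,4β-diol | CC(C)[Si](C(C)C)(C(C)C)OC=1C[C@@]2(C)[C@H](O)CC[C@H](O)C2=CC=1 | intermediate
12 | allyl bromide | C=CCBr | starting material
13 | 7β-allyl-1β,4β-dihydroxy-10β-methyldecal-5-en-8-one (7β epimer shown) | O=C1C[C@@]2(C)[C@H](O)CC[C@H](O)C2=C[C@@H]1CC=C | intermediate
14 | trilithium salt of 13 (O1 and O4 alkoxides, C7=C8 enolate) | [Li+].[Li+].[Li+].[O-]C=1C[C@@]2(C)[C@H]([O-])CC[C@H]([O-])C2=CC=1CC=C | intermediate
15 | 7β-allyl-10β-methyldecal-5-ene-1β,4β,8α-triol | O[C@H]1C[C@@]2(C)[C@H](O)CC[C@H](O)C2=C[C@@H]1CC=C | intermediate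
16 | 7β-allyl-1β,8α-dihydroxy-10β-methyldecal-5-en-4-one | O[C@H]1C[C@@]2(C)[C@H](O)CCC(=O)C2=C[C@@H]1CC=C | intermediate
17 | 7β-allyl-5α,6α-epoxy-1β,8α-dihydroxy-10β-methyldecalin-4-one | O[C@H]1C[C@@]2(C)[C@H](O)CCC(=O)[C@@]23O[C@H]3[C@@H]1CC=C | intermediate
18 | 7β-allyl-1β,6α,8α-trihydroxy-10β-methyl-5α-H-decalin-4-one | O[C@H]1C[C@@]2(C)[C@H](O)CCC(=O)[C@@H]2[C@@H](O)[C@@H]1CC=C | intermediate
19 | 7β-allyl-1β,6α-dihydroxy-10β-methyl-8α-(triethylsilyloxy)-5α-H-decalin-4-one | CC[Si](CC)(CC)O[C@H]1C[C@@]2(C)[C@H](O)CCC(=O)[C@@H]2[C@@H](O)[C@@H]1CC=C | intermediate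
20 | 7β-allyl-1β,6α-bis(tert-butyldimethylsilyloxy)-10β-methyl-8α-(triethylsilyloxy)-5α-H-decalin-4-one | CC[Si](CC)(CC)O[C@H]1C[C@@]2(C)[C@H](O[Si](C)(C)C(C)(C)C)CCC(=O)[C@@H]2[C@@H](O[Si](C)(C)C(C)(C)C)[C@@H]1CC=C | intermediate
21 | secondary ozonide of 20 (1,2,4-trioxolan-3-ylmethyl group on C7, both epimers at the acetal carbon) | CC[Si](CC)(CC)O[C@H]1C[C@@]2(C)[C@H](O[Si](C)(C)C(C)(C)C)CCC(=O)[C@@H]2[C@@H](O[Si](C)(C)C(C)(C)C)[C@@H]1CC3OCOO3 | intermediate
22 | 2-[1β,6α-bis(tert-butyldimethylsilyloxy)-10β-methyl-4-oxo-8α-(triethylsilyloxy)-5α-H-decalin-7β-yl]acetaldehyde | CC[Si](CC)(CC)O[C@H]1C[C@@]2(C)[C@H](O[Si](C)(C)C(C)(C)C)CCC(=O)[C@@H]2[C@@H](O[Si](C)(C)C(C)(C)C)[C@@H]1CC=O | intermediate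
23 | 2-[same decalin-7β-yl]prop-2-enal | CC[Si](CC)(CC)O[C@H]1C[C@@]2(C)[C@H](O[Si](C)(C)C(C)(C)C)CCC(=O)[C@@H]2[C@@H](O[Si](C)(C)C(C)(C)C)[C@@H]1C(=C)C=O | intermediate
24 | 2-[same decalin-7β-yl]prop-2-enoic acid | CC[Si](CC)(CC)O[C@H]1C[C@@]2(C)[C@H](O[Si](C)(C)C(C)(C)C)CCC(=O)[C@@H]2[C@@H](O[Si](C)(C)C(C)(C)C)[C@@H]1C(=C)C(=O)O | intermediate
25 | methyl ester of 24 | CC[Si](CC)(CC)O[C@H]1C[C@@]2(C)[C@H](O[Si](C)(C)C(C)(C)C)CCC(=O)[C@@H]2[C@@H](O[Si](C)(C)C(C)(C)C)[C@@H]1C(=C)C(=O)OC | intermediate
26 | methyl 2-[1β,6α-bis(tert-butyldimethylsilyloxy)-8α-hydroxy-10β-methyl-4-oxo-5α-H-decalin-7β-yl]prop-2-enoate | O[C@H]1C[C@@]2(C)[C@H](O[Si](C)(C)C(C)(C)C)CCC(=O)[C@@H]2[C@@H](O[Si](C)(C)C(C)(C)C)[C@@H]1C(=C)C(=O)OC | intermediate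
27 | ethyl 2-(hydroxymethyl)prop-2-enoate | C=C(CO)C(=O)OCC | starting material
28 | ethyl 2-[(tert-butyldimethylsilyloxy)methyl]prop-2-enoate | C=C(CO[Si](C)(C)C(C)(C)C)C(=O)OCC | intermediate
29 | 2-[(tert-butyldimethylsilyloxy)methyl]prop-2-enoic acid | C=C(CO[Si](C)(C)C(C)(C)C)C(=O)O | intermediate
30 | mixed anhydride of 29 with 2,4,6-trichlorobenzoic acid | C=C(CO[Si](C)(C)C(C)(C)C)C(=O)OC(=O)c1c(Cl)cc(Cl)cc1Cl | intermediate
31 | target with O1, O6 and the hydroxymethyl oxygen as tert-butyldimethylsilyl ethers | C=C(CO[Si](C)(C)C(C)(C)C)C(=O)O[C@H]1C[C@@]2(C)[C@H](O[Si](C)(C)C(C)(C)C)CCC(=O)[C@@H]2[C@@H](O[Si](C)(C)C(C)(C)C)[C@@H]1C(=C)C(=O)OC | intermediate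
32 | CNP0144895.1, methyl 2-[(1R,5S,6S,7S,8S,10R)-1,6-dihydroxy-8-{[2-(hydroxymethyl)prop-2-enoyl]oxy}-10-methyl-4-oxodecalin-7-yl]prop-2-enoate | C=C(CO)C(=O)O[C@H]1C[C@@]2(C)[C@H](O)CCC(=O)[C@@H]2[C@@H](O)[C@@H]1C(=C)C(=O)OC | target

**Step count.** Total: 23 steps. Longest linear sequence: 19 steps (steps 2, 4–19, 22, 23).

**Steps most likely to fail**

Step 6. The silyl group may be transferred to O4 instead of O8, or the C6=C7 bond of 9 may drift into conjugation with C4 before silylation; either process gives the isomeric dienol ether and misdirects steps 7 and 8. The fallback sets out from 8 and comes back to the route at 16. NaBH4 at −78 °C should reduce the less hindered C4 ketone of 8 to the 4-hydroxy enol silane F1. Saegusa–Ito oxidation then gives the 4-hydroxy-6-ene-1,8-dione F2, whose C5–H is no longer doubly activated. Deconjugative α-alkylation of its extended dienolate (KOt-Bu, t-BuOH, allyl bromide) gives the 7-allyl-4-hydroxy-5-ene-1,8-dione F3. The dissolving-metal conditions of step 9 reduce both the C8 and the C1 ketone to equatorial alcohols, giving the 5-ene-1β,4,8α-triol F4 (C4 epimers), and MnO2 converts F4 into 16.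

Step 8. Proton exchange between product and dienolate may cause double allylation, the dienolate may expel the C4 hydroxyl by vinylogous β-elimination, and the C5=C6 bond may move into conjugation with the C8 ketone. The fallback sets out from 9 and comes back at 13. The dienolate of 9 is trapped with allyl chloroformate and Et3N as the allyl dienyl carbonate F5. Luche reduction (NaBH4, CeCl3) of C1 and C4 gives the diol carbonate F6. Tsuji decarboxylative allylation (Pd(PPh3)4, THF) then delivers the allyl group to C7 within the ion pair, with no free fluoride-generated enolate, and gives 13.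

Step 9. Protonation at C7 may show poor facial selectivity, and some protonation at C5 would return a conjugated enone that is then over-reduced. The fallback sets out from 16 and comes back at 16 and makes no new compound. The C7 epimers are carried through step 10 and equilibrated at the enone stage through the dienolate (NaOMe, MeOH, 23 °C), where the 7β-allyl and 8α-hydroxyl groups are both equatorial; this is the same thermodynamic γ-epimerisation known for 6-substituted cyclohex-2-enones in fused systems.

**Further compounds**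

F1 | step 6 | cis-fused 4-hydroxy-10β-methyl-8-(triisopropylsilyloxy)decal-7-en-1-one (C4 epimers) | CC(C)[Si](C(C)C)(C(C)C)OC=1C[C@@]2(C)C(=O)CCC(O)[C@H]2CC=1
F2 | step 6 | cis-fused 4-hydroxy-10β-methyldecal-6-ene-1,8-dione (C4 epimers) | O=C1C[C@@]2(C)C(=O)CCC(O)[C@H]2C=C1
F3 | step 6 | 7β-allyl-4-hydroxy-10β-methyldecal-5-ene-1,8-dione (C4 epimers) | O=C1C[C@@]2(C)C(=O)CCC(O)C2=C[C@@H]1CC=C
F4 | step 6 | 7β-allyl-10β-methyldecal-5-ene-1β,4,8α-triol (C4 epimers) | O[C@H]1C[C@@]2(C)[C@H](O)CCC(O)C2=C[C@@H]1CC=C
F5 | step 8 | allyl (4aR)-4a-methyl-1,4-dioxo-1,2,3,4,4a,5-hexahydronaphthalen-6-yl carbonate (5,7-diene, O8 allyl carbonate) | C=CCOC(=O)OC=1C[C@@]2(C)C(=O)CCC(=O)C2=CC=1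
F6 | step 8 | allyl 1β,4β-dihydroxy-10β-methyldecala-5,7-dien-8-yl carbonate | C=CCOC(=O)OC=1C[C@@]2(C)[C@H](O)CC[C@H](O)C2=CC=1
F0 | step 9 | none | none
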